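**Plan**
- Retrosynthesis first removes the two O–SO3H bonds (at O3 and O7) and the benzyl ethers of ring B, then the C3–O bond, which is introduced by oxidising C2=C3 of a flavone.
- The pyranone ring C is then cut at C4a–C4, C4–C3 and O1–C2. This is possible because the C4 carbonyl lies between C4a of the phloroglucinol-derived ring A (whose neighbour C8a carries O1) and the C3=C2 unit bearing the catechol ring B, so C4 can be supplied as carbon monoxide.
- Forward: ring A is prepared as an o-iodophenol from phloroglucinol and ring B as an arylacetylene from the dibenzylated aldehyde; ring C closes in one palladium-catalysed operation from iodophenol, CO and alkyne.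
- C3 is then oxygenated and the MOM ethers removed, the 3- and 7-hydroxyls are sulfated while the chelated 5-OH stays free, and the benzyl ethers are hydrogenolysed last.
- Stereochemistry: the target has no stereocentre; the only stereogenic intermediate, a racemic epoxide, is consumed on aromatisation.

Key step: step 4

Remark: the target is achiral, so there is no enantiomer to select; its sulfate monoesters are drawn as free acids, so the route carries them as the dipotassium salt and protonates only at the very end (the free acid should be kept cold, the potassium salt being the storable form).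

**Route**

Step 1
Reactants: 1 phloroglucinol
Product: 2 3,5-bis(methoxymethoxy)phenol
Conditions: MOMCl (2.0 equiv), i-Pr2NEt (2.4 equiv), DMF, 0 °C → rt; chromatography
Reagents that add atoms: chloromethyl methyl ether, COCCl
Why: Base-mediated O-alkylation of a phenol with MOMCl (Williamson-type ether formation) on three equivalent hydroxyls should give the bis-ether as the main component at two equivalents of reagent, separable by chromatography from the mono- and tris-ethers.

Step 2
Reactants: 2 3,5-bis(methoxymethoxy)phenol
Product: 3 2-iodo-3,5-bis(methoxymethoxy)phenol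
Conditions: I2 (1.0 equiv), NaHCO3, THF–H2O (1:1), 0 °C
Reagents that add atoms: iodine, II
Why: Electrophilic aromatic iodination of the phenoxide with I2/bicarbonate, the conditions that turn resorcinol into 2-iodoresorcinol, should attack one of the two equivalent positions ortho to the free hydroxyl in preference to C4, which is flanked by two bulkier MOM ethers, and the acetals are stable at this pH.

Step 3
Reactants: 4 3,4-bis(benzyloxy)benzaldehyde
Product: 5 4-ethynyl-1,2-bis(benzyloxy)benzene
Conditions: dimethyl (1-diazo-2-oxopropyl)phosphonate (1.3 equiv), K2CO3 (2 equiv), MeOH, rt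
Reagents that add atoms: dimethyl (1-diazo-2-oxopropyl)phosphonate, COP(=O)(OC)C(=[N+]=[N-])C(C)=O
Why: Seyferth–Gilbert homologation in its Ohira–Bestmann form, in which methanolysis of the acetyl group frees the diazophosphonate anion that olefinates the aldehyde and the resulting diazoalkene loses N2 with 1,2-hydride shift to the terminal alkyne, under conditions that leave benzyl ethers untouched.

Step 4
Reactants: 3 2-iodo-3,5-bis(methoxymethoxy)phenol; 5 4-ethynyl-1,2-bis(benzyloxy)benzene; 6 carbon monoxide
Product: 9 3',4'-bis(benzyloxy)-5,7-bis(methoxymethoxy)flavone, via o-hydroxyaryl ynone 7 (not isolated), via enaminone 8 (not isolated)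
Conditions: PdCl2(dppf) (5 mol %), CO (20 bar), Et2NH (solvent), 120 °C, autoclave
Reagents that add atoms: none
Why: Pd(0) inserts into the C–I bond of 3, migratory insertion of CO gives an aroyl–Pd(II) species, and amine-assisted alkynylation with 5 followed by reductive elimination forms C4a–C4 and C4–C3 in ynone 7. Diethylamine then adds to the β-carbon of the ynone to give enaminone 8, and the ortho phenoxide attacks that same carbon and expels the amine, forming O1–C2. The closest known reaction type is the palladium-catalysed carbonylative Sonogashira coupling–cyclisation of o-iodophenols with terminal alkynes in a secondary amine, which delivers flavones. The one new ring, the pyranone, closes by intramolecular addition–elimination at the enaminone, in net terms a 6-endo-dig oxa-Michael closure, and no stereocentre is formed. The step needs carbonylative rather than direct coupling, which CO pressure and the fast CO insertion of the electron-rich aryl–palladium should secure, and six- rather than five-membered closure (aurone), which the amine adduct enforces by making the β-carbon the only electrophilic site. Only the one free hydroxyl ortho to iodine can cyclise because the other two oxygens of 3 are MOM ethers, so a single flavone regioisomer should result.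

Step 5
Reactants: 9 3',4'-bis(benzyloxy)-5,7-bis(methoxymethoxy)flavone
Product: 12 3',4'-di-O-benzylquercetin, via flavone 2,3-epoxide 10 (not isolated), via 3-hydroxyflavone bis-MOM ether 11 (not isolated)
Conditions: DMDO (acetone solution, 3–4 equiv in portions), CH2Cl2, 0 °C → rt; evaporate; then conc. HCl, MeOH–THF (1:1), 50 °C
Reagents that add atoms: dimethyldioxirane, CC1(C)OO1
Why: Dimethyldioxirane epoxidation of the flavone C2=C3 bond followed by acid isomerisation of the 2,3-epoxide (opening to the C2 oxocarbenium ion stabilised by O1 and the aryl group, then loss of H-3) is the established flavone-to-flavonol conversion, the same methanolic HCl cleaves both MOM acetals by transacetalisation while aryl benzyl ethers survive, and the two stereocentres of racemic 10 vanish on aromatisation.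

Step 6
Reactants: 12 3',4'-di-O-benzylquercetin
Product: 14 dipotassium 3',4'-di-O-benzylquercetin 3,7-disulfate, via bis(pyridinium) disulfate 13 (not isolated)
Conditions: SO3·pyridine (6 equiv), pyridine, rt; then aq. KHCO3 to pH 8; Sephadex LH-20
Reagents that add atoms: sulfur trioxide–pyridine complex, O=S(=O)([O-])[n+]1ccccc1; potassium hydrogen carbonate, [K+].OC(=O)[O-]
Why: O-Sulfation of phenols with the SO3·pyridine complex should esterify the acidic 7-OH and the enolic 3-OH, while the 5-OH, held in a strong hydrogen bond to the C4 carbonyl and the least nucleophilic of the three, should stay free at room temperature with limited excess, and bicarbonate then exchanges pyridinium for potassium.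

Step 7
Reactants: 14 dipotassium 3',4'-di-O-benzylquercetin 3,7-disulfate
Product: 16 quercetin 3,7-di-O-sulfate, via dipotassium quercetin 3,7-disulfate 15 (not isolated)
Conditions: H2 (1 atm), 10% Pd/C, MeOH–H2O (4:1), rt; filter; then 1 M HCl (2.0 equiv), 0 °C; freeze-dry, take up in cold EtOH, filter off KCl
Reagents that add atoms: none
Why: Catalytic hydrogenolysis of aryl benzyl ethers over Pd/C leaves aryl sulfate salts and the tetrasubstituted flavonol C2=C3 bond untouched, the potassium salt carries no amine that could poison the catalyst, and brief cold treatment with exactly two equivalents of HCl protonates the disulfate.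

**Compound list**

1 | phloroglucinol (benzene-1,3,5-triol) | Oc1cc(O)cc(O)c1 | starting material
2 | 3,5-bis(methoxymethoxy)phenol | COCOc1cc(O)cc(OCOC)c1 | intermediate
3 | 2-iodo-3,5-bis(methoxymethoxy)phenol | COCOc1cc(O)c(I)c(OCOC)c1 | intermediate
4 | 3,4-bis(benzyloxy)benzaldehyde | O=Cc1ccc(OCc2ccccc2)c(OCc2ccccc2)c1 | starting material
5 | 4-ethynyl-1,2-bis(benzyloxy)benzene | C#Cc1ccc(OCc2ccccc2)c(OCc2ccccc2)c1 | intermediate
6 | carbon monoxide | [C-]#[O+] | starting material
7 | 3-[3,4-bis(benzyloxy)phenyl]-1-[2-hydroxy-4,6-bis(methoxymethoxy)phenyl]prop-2-yn-1-one (not isolated) | COCOc1cc(O)c(C(=O)C#Cc2ccc(OCc3ccccc3)c(OCc3ccccc3)c2)c(OCOC)c1 | intermediate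
8 | (E)-3-[3,4-bis(benzyloxy)phenyl]-3-(diethylamino)-1-[2-hydroxy-4,6-bis(methoxymethoxy)phenyl]prop-2-en-1-one (not isolated; geometry of no consequence) | CCN(CC)/C(=C/C(=O)c1c(O)cc(OCOC)cc1OCOC)c1ccc(OCc2ccccc2)c(OCc2ccccc2)c1 | intermediate
9 | 3',4'-bis(benzyloxy)-5,7-bis(methoxymethoxy)flavone | COCOc1cc(OCOC)c2c(c1)oc(-c1ccc(OCc3ccccc3)c(OCc3ccccc3)c1)cc2=O | intermediate
10 | cis-2,3-epoxide of 9, racemic, one enantiomer drawn (not isolated) | O=C1c2c(OCOC)cc(OCOC)cc2O[C@]2(c3ccc(OCc4ccccc4)c(OCc4ccccc4)c3)O[C@H]12 | intermediate
11 | 3',4'-bis(benzyloxy)-3-hydroxy-5,7-bis(methoxymethoxy)flavone (not isolated) | COCOc1cc(OCOC)c2c(c1)oc(-c1ccc(OCc3ccccc3)c(OCc3ccccc3)c1)c(O)c2=O | intermediate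
12 | 3',4'-di-O-benzylquercetin (2-[3,4-bis(benzyloxy)phenyl]-3,5,7-trihydroxy-4H-chromen-4-one) | O=c1c(O)c(-c2ccc(OCc3ccccc3)c(OCc3ccccc3)c2)oc2cc(O)cc(O)c12 | intermediate
13 | bis(pyridinium) 3',4'-di-O-benzylquercetin 3,7-disulfate (not isolated) | O=c1c(OS(=O)(=O)[O-])c(-c2ccc(OCc3ccccc3)c(OCc3ccccc3)c2)oc2cc(OS(=O)(=O)[O-])cc(O)c12.c1cc[nH+]cc1.c1cc[nH+]cc1 | intermediate
14 | dipotassium 3',4'-di-O-benzylquercetin 3,7-disulfate | O=c1c(OS(=O)(=O)[O-])c(-c2ccc(OCc3ccccc3)c(OCc3ccccc3)c2)oc2cc(OS(=O)(=O)[O-])cc(O)c12.[K+].[K+] | intermediate
15 | dipotassium quercetin 3,7-disulfate (not isolated) | O=c1c(OS(=O)(=O)[O-])c(-c2ccc(O)c(O)c2)oc2cc(OS(=O)(=O)[O-])cc(O)c12.[K+].[K+] | intermediate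
16 | quercetin 3,7-di-O-sulfate (bis(hydrogen sulfate), achiral) | O=c1c(OS(=O)(=O)O)c(-c2ccc(O)c(O)c2)oc2cc(OS(=O)(=O)O)cc(O)c12 | target

**Step count**

Total steps: 7. Longest linear sequence: 6 steps (steps 1, 2, 4, 5, 6, 7 from phloroglucinol); the alkyne arm joins after one step.

**Steps most likely to fail**

Step 4. Oxidative addition at the doubly ortho-substituted, electron-rich C–I bond may be slow, and the aroyl-palladium may be intercepted by diethylamine (amide formation) or by-passed by CO-free coupling, so that little ynone reaches the cyclisation. The fallback gives up carbon monoxide as the C4 source and builds the same ynone by polar chemistry, setting out from alkyne 5. Commercial 2,4,6-trihydroxybenzaldehyde is bis-protected (MOMCl, i-Pr2NEt, CH2Cl2; the chelated ortho-hydroxyl stays free) to 2-hydroxy-4,6-bis(methoxymethoxy)benzaldehyde F1. Alkyne 5 is deprotonated (n-BuLi, 2.2 equiv, THF, −78 °C) and added to F1 to give the racemic propargylic alcohol 3-[3,4-bis(benzyloxy)phenyl]-1-[2-hydroxy-4,6-bis(methoxymethoxy)phenyl]prop-2-yn-1-ol F2. MnO2 in CH2Cl2 should oxidise F2 to ynone 7, and Et2NH in EtOH at reflux should take 7 through enaminone 8 to flavone 9, where the route is rejoined.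

Step 2. Iodination may occur para to the free hydroxyl (between the two MOM ethers) or twice, giving material whose iodine cannot be flanked by the ring-closing oxygen. The fallback removes the regiochemical question by iodinating before any protection and lets symmetry decide; it sets out from phloroglucinol 1 and returns at flavone 9. Treatment of 1 with I2/NaHCO3 in THF–H2O at 0 °C, where all three ring positions are equivalent, should give 2-iodobenzene-1,3,5-triol F3, and Ac2O/pyridine its triacetate 2-iodobenzene-1,3,5-triyl triacetate F4. F4, alkyne 5 and carbon monoxide 6 are then joined under the iodophenol-acetate variant of the annulation (PdCl2(PPh3)2, dppp, thiourea, Et2NH, DBU, CO 1 atm, 40 °C). Coupling should give the ynone triacetate 2-{3-[3,4-bis(benzyloxy)phenyl]propynoyl}benzene-1,3,5-triyl triacetate F5, which is not isolated. Diethylamine removes its acetyl groups and adds to the triple bond, and either of the two equivalent ortho oxygens closes the ring to 3',4'-bis(benzyloxy)-5,7-dihydroxyflavone F6. MOMCl/NaH in DMF then converts F6 into 9.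

Step 5. Epoxidation of the electron-poor C2=C3 bond may be slow enough that C–H oxidation at the benzylic and acetal positions competes. The fallback replaces electrophilic oxygen transfer by deprotonation–borylation–oxidation; it sets out from flavone 9 and returns at flavonol 11. LDA (THF, −78 °C) should remove H-3 of 9, B(OMe)3 traps the 3-lithio species as dimethyl {2-[3,4-bis(benzyloxy)phenyl]-5,7-bis(methoxymethoxy)-4-oxo-4H-chromen-3-yl}boronate F7, and H2O2/AcOH oxidises the C–B bond to give 11. The methanolic HCl stage of step 5 then converts 11 into 12.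

**Further compounds**

F1 | step 4 | 2-hydroxy-4,6-bis(methoxymethoxy)benzaldehyde | COCOc1cc(O)c(C=O)c(OCOC)c1
F2 | step 4 | racemic 3-[3,4-bis(benzyloxy)phenyl]-1-[2-hydroxy-4,6-bis(methoxymethoxy)phenyl]prop-2-yn-1-ol | COCOc1cc(O)c(C(O)C#Cc2ccc(OCc3ccccc3)c(OCc3ccccc3)c2)c(OCOC)c1
F3 | step 2 | 2-iodobenzene-1,3,5-triol | Oc1cc(O)c(I)c(O)c1
F4 | step 2 | 2-iodobenzene-1,3,5-triyl triacetate | CC(=O)Oc1cc(OC(C)=O)c(I)c(OC(C)=O)c1
F5 | step 2 | 2-{3-[3,4-bis(benzyloxy)phenyl]propynoyl}benzene-1,3,5-triyl triacetate | CC(=O)Oc1cc(OC(C)=O)c(C(=O)C#Cc2ccc(OCc3ccccc3)c(OCc3ccccc3)c2)c(OC(C)=O)c1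
F6 | step 2 | 3',4'-bis(benzyloxy)-5,7-dihydroxyflavone | O=c1cc(-c2ccc(OCc3ccccc3)c(OCc3ccccc3)c2)oc2cc(O)cc(O)c12
F7 | step 5 | dimethyl {2-[3,4-bis(benzyloxy)phenyl]-5,7-bis(methoxymethoxy)-4-oxo-4H-chromen-3-yl}boronate | COCOc1cc(OCOC)c2c(c1)oc(-c1ccc(OCc3ccccc3)c(OCc3ccccc3)c1)c(B(OC)OC)c2=O
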